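Numbering used throughout: oxolane O1, C2 (bears ring A), C3 (bears C9H2–O–acyl), C4 (bears C7'H2–ring B), C5H2. The retrosynthesis cuts the C9O–acyl ester bond first. C7' is then tied back to the C9 oxygen and C5 is raised to a lactone carbonyl, after which the C4–C7' bond is cut, and last the C2–C3 bond together with the O1–C5 lactone bond.
Enabling feature: C9 on C3 and C7' on C4 lie on the same face of the oxolane, so the chain C4–C3–C9–O–C7' can exist as a second, cis-fused oxolane. Its C7'–O bond is benzylic to the electron-rich ring B and can be removed reductively afterwards.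
Forward order: an allylboration joins the ring-A aldehyde to a ring-B benzyloxymethyl allylboronate (C2–C3). Hydroboration and oxidative lactonisation close the first ring, and diazo transfer at C4 followed by Rh2(OAc)4-catalysed carbene insertion into C7'–H closes the second. Lactone-to-ether reduction, hydrogenolytic opening of the second ring, phenol release and acylation finish the route.
Stereochemistry: C2 (S) comes from a chiral phosphoric acid. C3 (R) comes from the E-boronate through a chair transition state (anti, hence 2,3-trans). C4 (R) comes from the obligatory cis ring fusion of the insertion, and the extra centre C7' is erased.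
Ring A travels as its tosylate (electron-poor, guards C2–O). Ring B travels as its benzyl ether (electron-rich, activates C7'–H and later C7'–O).

Key step: step 10

Assumption: the sense of induction of the phosphoric acid is taken from simple aromatic aldehydes, where the (R)-acid sends the allyl group to the Re face. The (S)-acid is therefore specified. If the functionalised boronate reverses the sense, the (R)-acid is used and nothing else changes.

Step 1
Reactants: 1 vanillin
Product: 2 4-formyl-2-methoxyphenyl 4-methylbenzenesulfonate (O-tosylvanillin)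
Conditions: TsCl, K2CO3, acetone, reflux
Reagents that add atoms: p-toluenesulfonyl chloride, Cc1ccc(cc1)S(=O)(=O)Cl
Why: O-sulfonylation of the phenoxide is routine, and the electron-withdrawing sulfonate is chosen because it later shields the ring-A benzylic C2–O bond from Lewis acid and hydrogenolysis and survives every step up to step 14.

Step 2
Reactants: 3 vanillyl alcohol
Product: 4 [4-(benzyloxy)-3-methoxyphenyl]methanol
Conditions: BnBr, K2CO3, DMF, rt
Reagents that add atoms: benzyl bromide, BrCc1ccccc1
Why: Williamson ether synthesis in which the carbonate deprotonates only the phenol, so the benzylic alcohol stays free.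

Step 3
Reactants: 4 [4-(benzyloxy)-3-methoxyphenyl]methanol
Product: 5 1-(benzyloxy)-4-(chloromethyl)-2-methoxybenzene
Conditions: SOCl2, CH2Cl2, 0 °C
Reagents that add atoms: thionyl chloride, O=S(Cl)Cl
Why: Chlorodehydroxylation of an electron-rich benzylic alcohol is fast at 0 °C and leaves the aryl benzyl ether untouched, and the chloride is used without storage.

Step 4
Reactants: 5 1-(benzyloxy)-4-(chloromethyl)-2-methoxybenzene; 6 (E)-but-2-ene-1,4-diol
Product: 7 (E)-4-{[4-(benzyloxy)-3-methoxybenzyl]oxy}but-2-en-1-ol
Conditions: NaH, 6 (4 equiv), THF/DMF, 0 °C; then 5, Bu4NI (10 mol %), rt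
Reagents that add atoms: none
Why: Williamson ether synthesis with the monoalkoxide of a fourfold excess of the diol favours the monoether statistically and does not touch the E double bond.

Step 5
Reactants: 7 (E)-4-{[4-(benzyloxy)-3-methoxybenzyl]oxy}but-2-en-1-ol
Product: 8 2-[(E)-4-{[4-(benzyloxy)-3-methoxybenzyl]oxy}but-2-en-1-yl]-4,4,5,5-tetramethyl-1,3,2-dioxaborolane
Conditions: B2pin2 (1.5 equiv), [Pd(MeCN)4](BF4)2 (5 mol %), DMSO/MeOH 1:1, 40 °C
Reagents that add atoms: bis(pinacolato)diboron, CC1(C)OB(OC1(C)C)B1OC(C)(C)C(C)(C)O1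
Why: Palladium-catalysed direct borylation of an allylic alcohol runs through a π-allyl intermediate on palladium that takes up boron at its unsubstituted terminus, which should give the linear boronate with the E geometry kept.

Step 6
Reactants: 2 O-tosylvanillin; 8 (E)-allylboronate
Product: 10 4-[(1S,2R)-2-({[4-(benzyloxy)-3-methoxybenzyl]oxy}methyl)-1-hydroxybut-3-en-1-yl]-2-methoxyphenyl 4-methylbenzenesulfonate (anti), via pinacol borate 9 (not isolated)
Conditions: (S)-TRIP [(S)-3,3'-bis(2,4,6-triisopropylphenyl)-1,1'-binaphthyl-2,2'-diyl hydrogen phosphate] (5 mol %), 4 Å molecular sieves, toluene, −30 °C; aq NaHCO3 work-up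
Reagents that add atoms: none
Why: Chiral phosphoric acid catalysed allylboration through a closed chair (Zimmerman–Traxler) transition state, in which the E-boronate holds C9 equatorial and so gives the anti relation that fixes C3 as R, while the (S)-acid, hydrogen-bonded to a boronate oxygen and to the formyl hydrogen, should expose the Si face of 2 and fix C2 as S.

Step 7
Reactants: 10 anti-homoallylic alcohol
Product: 12 4-[(1S,2R)-2-({[4-(benzyloxy)-3-methoxybenzyl]oxy}methyl)-1,4-dihydroxybutyl]-2-methoxyphenyl 4-methylbenzenesulfonate, via bis(9-BBN) adduct 11 (not isolated)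
Conditions: 9-BBN (2.5 equiv), THF, 0 °C to rt; then 30% H2O2, aq NaOAc, 0 °C to rt
Reagents that add atoms: hydrogen peroxide, OO; 9-borabicyclo[3.3.1]nonane, B1C2CCCC1CCC2 (stays only in 11)
Why: Anti-Markovnikov hydroboration–oxidation, in which bulky 9-BBN places boron on the terminal carbon of the monosubstituted alkene (one further equivalent is taken up by the free hydroxyl) and the buffered peroxide oxidation spares the aryl sulfonate, with no stereocentre touched.

Step 8
Reactants: 12 1,4-diol
Product: 14 4-[(2S,3R)-3-({[4-(benzyloxy)-3-methoxybenzyl]oxy}methyl)-5-oxooxolan-2-yl]-2-methoxyphenyl 4-methylbenzenesulfonate (2,3-trans lactone), via lactol 13 (not isolated)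
Conditions: TEMPO (20 mol %), PhI(OAc)2 (2.5 equiv), CH2Cl2, rt
Reagents that add atoms: none
Why: TEMPO/PhI(OAc)2 oxidative lactonisation, in which the oxoammonium salt oxidises the primary alcohol far faster than the hindered, electron-poor secondary benzylic one, the hydroxy aldehyde closes to lactol 13 and this is oxidised on to the γ-lactone with C2 and C3 unchanged.

Step 9
Reactants: 14 trans-lactone; 15 4-acetamidobenzenesulfonyl azide
Product: 17 4-[(2S,3R)-3-({[4-(benzyloxy)-3-methoxybenzyl]oxy}methyl)-4-diazo-5-oxooxolan-2-yl]-2-methoxyphenyl 4-methylbenzenesulfonate (α-diazo lactone), via trifluoroacetyl lactone 16 (not isolated)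
Conditions: LiN(SiMe3)2 (1.1 equiv), THF, −78 °C; CF3CO2CH2CF3 (1.2 equiv); 5% HCl quench; crude 16, 15 (1.5 equiv), Et3N (1.5 equiv), H2O (1 equiv), MeCN, rt
Reagents that add atoms: 2,2,2-trifluoroethyl trifluoroacetate, O=C(OCC(F)(F)F)C(F)(F)F (stays only in 16)
Why: Deacylative Regitz diazo transfer, needed because the lactone alone is not acidic enough, so its lithium enolate (which has no leaving group on C3 and cannot eliminate) is first trifluoroacetylated at C4 and the activated dicarbonyl compound 16 then takes N2 from 15 while the trifluoroacetyl group leaves on the sulfonamide.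

Step 10
Reactants: 17 α-diazo lactone
Product: 19 (3S,3aR,6R,6aS)-6-[4-(benzyloxy)-3-methoxyphenyl]-3-[3-methoxy-4-(tosyloxy)phenyl]tetrahydro-1H,3H-furo[3,4-c]furan-1-one (cis-fused; ring A exo at C2; ring B endo at C7'), via Rh2(OAc)4 carbene 18 (not isolated)
Conditions: Rh2(OAc)4 (2 mol %), CH2Cl2, reflux, 17 added by syringe pump over 4 h (final 0.01 M)
Reagents that add atoms: dirhodium tetraacetate, CC(=O)[O-].CC(=O)[O-].CC(=O)[O-].CC(=O)[O-].[Rh+2].[Rh+2] (bound only in 18; nothing stays in 19)
Why: Rh2(OAc)4 expels N2 from 17, and the electrophilic carbene 18 at C4 inserts, through a concerted three-centre transition state with hydride-transfer character, into a C7'–H bond of the ring-B benzyl ether on C9. The closest known reaction is the dirhodium-catalysed 1,5 C–H insertion of α-diazo-γ-butyrolactones into benzylic ether C–H bonds, which gives furofuranones. The one ring that closes, the oxolane C4–C3–C9–O–C7', forms by 1,5-insertion, that is by C4–C7' bond formation through a five-membered cyclic array, the preferred ring size for such carbenes. C4 is controlled by C3, because two fused five-membered rings tolerate only a cis junction, so the new bond forms on the face that carries C9 and the migrating hydrogen ends up on C4 cis to H3, which is the 3,4-cis relation of the target. C7' is controlled by the transition-state conformation, in which ring B is expected to turn to the concave face (endo, cis to the lactone carbonyl), but the outcome is immaterial since C7' becomes CH2 in step 13. The step needs chemoselectivity over 1,2-hydride migration from C3, over oxonium ylide formation and over attack on the arenes, and this is secured by the double activation of C7'–H (ether oxygen plus p-alkoxyaryl group), by the strain of the four-membered ylide, by the tosylate that deactivates ring A and by slow addition, which keeps carbene dimerisation down.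

Step 11
Reactants: 19 furofuranone
Product: 20 lactol of 19 (C5–OH; both anomers; C2 C3 C4 C7' as in 19)
Conditions: i-Bu2AlH (1.2 equiv), CH2Cl2, −78 °C; aq potassium sodium tartrate
Reagents that add atoms: none
Why: Partial reduction of a γ-lactone with i-Bu2AlH stops at the tetrahedral aluminium alkoxide at −78 °C, and the aryl sulfonate and the benzyl ethers are inert under these conditions.

Step 12
Reactants: 20 lactol
Product: 21 (1S,3aR,4R,6aR)-4-[4-(benzyloxy)-3-methoxyphenyl]-1-[3-methoxy-4-(tosyloxy)phenyl]tetrahydro-1H,3H-furo[3,4-c]furan (endo,exo-furofuran)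
Conditions: Et3SiH (3 equiv), BF3·OEt2 (1.5 equiv), CH2Cl2, −78 to −40 °C; aq NaHCO3
Reagents that add atoms: none
Why: Ionic deoxygenation of a lactol (Lewis acid ionisation, then hydride transfer from the silane) is much faster at low temperature than ionisation of the C7'–O ether, the tosylated ring A keeps C2–O from ionising, and any epimerisation or early reductive cleavage at C7' would be harmless because that centre is removed in step 13.

Step 13
Reactants: 21 endo,exo-furofuran
Product: 23 4-[(2S,3R,4R)-4-(4-hydroxy-3-methoxybenzyl)-3-(hydroxymethyl)oxolan-2-yl]-2-methoxyphenyl 4-methylbenzenesulfonate (ring-A O-tosyl-lariciresinol), via free phenol 22 (not isolated)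
Conditions: H2 (1–3 atm), Pd(OH)2/C, EtOH/EtOAc, rt
Reagents that add atoms: none
Why: Catalytic hydrogenolysis first removes the phenolic benzyl group and then cleaves the strained endo C7'–O bond para to the freed phenol (the known opening of furofuran lignans to 2-aryl-4-benzyloxolanes), whereas the C2–O bond next to the electron-poor tosyloxy ring should react far more slowly, and C2, C3 and C4 are not involved so the 3,4-cis relation stays.

Step 14
Reactants: 23 ring-A O-tosyl-lariciresinol
Product: 24 (+)-lariciresinol
Conditions: Mg turnings (10 equiv), MeOH, rt; aq NH4Cl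
Reagents that add atoms: none
Why: Reductive S–O cleavage of an aryl tosylate by electron transfer from Mg in MeOH frees the ring-A phenol at room temperature without hot alkali, which avoids quinone methide formation and epimerisation at C2.

Step 15
Reactants: 24 (+)-lariciresinol
Product: 25 (+)-9'-isovaleroxylariciresinol
Conditions: (i-PrCH2CO)2O (2 equiv), Novozym 435 (immobilised Candida antarctica lipase B), acetone/t-BuOMe, 45 °C
Reagents that add atoms: isovaleric anhydride, CC(C)CC(=O)OC(=O)CC(C)C
Why: Lipase-catalysed acyl transfer reaches primary aliphatic alcohols but not phenols, as known for vanillyl alcohol and for polyphenolic flavonolignans, so the only aliphatic hydroxyl (C9–OH) should be esterified with both phenols left free.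

Compound list
1 | vanillin | COc1cc(C=O)ccc1O | starting material
2 | 4-formyl-2-methoxyphenyl 4-methylbenzenesulfonate | COc1cc(C=O)ccc1OS(=O)(=O)c1ccc(C)cc1 | intermediate
3 | vanillyl alcohol | COc1cc(CO)ccc1O | starting material
4 | [4-(benzyloxy)-3-methoxyphenyl]methanol | COc1cc(CO)ccc1OCc1ccccc1 | intermediate
5 | 1-(benzyloxy)-4-(chloromethyl)-2-methoxybenzene | COc1cc(CCl)ccc1OCc1ccccc1 | intermediate
6 | (E)-but-2-ene-1,4-diol | OC/C=C/CO | starting material
7 | (E)-4-{[4-(benzyloxy)-3-methoxybenzyl]oxy}but-2-en-1-ol | OC/C=C/COCc1ccc(OCc2ccccc2)c(OC)c1 | intermediate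
8 | (E)-allylboronic acid pinacol ester of 7 | CC1(C)OB(C/C=C/COCc2ccc(OCc3ccccc3)c(OC)c2)OC1(C)C | intermediate
9 | pinacol borate of 10 (C2–O–Bpin; not isolated) | CC1(C)OB(O[C@H](c2ccc(OS(=O)(=O)c3ccc(C)cc3)c(OC)c2)[C@H](C=C)COCc2ccc(OCc3ccccc3)c(OC)c2)OC1(C)C | intermediate
10 | (1S,2R)-anti-homoallylic alcohol | O[C@H](c1ccc(OS(=O)(=O)c2ccc(C)cc2)c(OC)c1)[C@H](C=C)COCc1ccc(OCc2ccccc2)c(OC)c1 | intermediate
11 | bis(9-BBN) adduct of 10 (C5–B and C2–O–B; not isolated) | B1(O[C@H](c2ccc(OS(=O)(=O)c3ccc(C)cc3)c(OC)c2)[C@H](CCB2C3CCCC2CCC3)COCc2ccc(OCc3ccccc3)c(OC)c2)C2CCCC1CCC2 | intermediate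
12 | (1S,2R)-1,4-diol | O[C@H](c1ccc(OS(=O)(=O)c2ccc(C)cc2)c(OC)c1)[C@H](CCO)COCc1ccc(OCc2ccccc2)c(OC)c1 | intermediate
13 | monocyclic lactol (C5–OH, anomers; not isolated) | C1C(O)O[C@H](c2ccc(OS(=O)(=O)c3ccc(C)cc3)c(OC)c2)[C@H]1COCc1ccc(OCc2ccccc2)c(OC)c1 | intermediate
14 | (2S,3R)-trans-lactone | C1C(=O)O[C@H](c2ccc(OS(=O)(=O)c3ccc(C)cc3)c(OC)c2)[C@H]1COCc1ccc(OCc2ccccc2)c(OC)c1 | intermediate
15 | 4-acetamidobenzenesulfonyl azide | CC(=O)Nc1ccc(cc1)S(=O)(=O)N=[N+]=[N-] | starting material
16 | C4-trifluoroacetyl lactone (C4 labile; not isolated) | FC(F)(F)C(=O)C1C(=O)O[C@H](c2ccc(OS(=O)(=O)c3ccc(C)cc3)c(OC)c2)[C@H]1COCc1ccc(OCc2ccccc2)c(OC)c1 | intermediate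
17 | (2S,3R)-α-diazo lactone | [N-]=[N+]=C1C(=O)O[C@H](c2ccc(OS(=O)(=O)c3ccc(C)cc3)c(OC)c2)[C@H]1COCc1ccc(OCc2ccccc2)c(OC)c1 | intermediate
18 | Rh2(OAc)4 carbene at C4 (not isolated) | CC(=O)[O-].CC(=O)[O-].CC(=O)[O-].CC(=O)[O-].[Rh+2].[Rh+2]=C1C(=O)O[C@H](c2ccc(OS(=O)(=O)c3ccc(C)cc3)c(OC)c2)[C@H]1COCc1ccc(OCc2ccccc2)c(OC)c1 | intermediate
19 | (3S,3aR,6R,6aS)-cis-fused diaryl furofuranone | COc1cc([C@H]2[C@H]3C(=O)O[C@H](c4ccc(OS(=O)(=O)c5ccc(C)cc5)c(OC)c4)[C@H]3CO2)ccc1OCc1ccccc1 | intermediate
20 | bicyclic lactol of 19 (anomers) | COc1cc([C@H]2[C@H]3C(O)O[C@H](c4ccc(OS(=O)(=O)c5ccc(C)cc5)c(OC)c4)[C@H]3CO2)ccc1OCc1ccccc1 | intermediate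
21 | (1S,3aR,4R,6aR)-endo,exo-furofuran | COc1cc([C@H]2[C@H]3CO[C@H](c4ccc(OS(=O)(=O)c5ccc(C)cc5)c(OC)c4)[C@H]3CO2)ccc1OCc1ccccc1 | intermediate
22 | debenzylated furofuran (ring-B phenol; not isolated) | COc1cc([C@H]2[C@H]3CO[C@H](c4ccc(OS(=O)(=O)c5ccc(C)cc5)c(OC)c4)[C@H]3CO2)ccc1O | intermediate
23 | (2S,3R,4R)-ring-A O-tosyl-lariciresinol | COc1cc(C[C@H]2CO[C@H](c3ccc(OS(=O)(=O)c4ccc(C)cc4)c(OC)c3)[C@H]2CO)ccc1O | intermediate
24 | (+)-lariciresinol, (2S,3R,4R) | COc1cc(C[C@H]2CO[C@H](c3ccc(O)c(OC)c3)[C@H]2CO)ccc1O | intermediate
25 | (+)-9'-isovaleroxylariciresinol, [(2S,3R,4R)-2-(4-hydroxy-3-methoxyphenyl)-4-(4-hydroxy-3-methoxybenzyl)oxolan-3-yl]methyl 3-methylbutanoate | COc1cc(C[C@H]2CO[C@H](c3ccc(O)c(OC)c3)[C@H]2COC(=O)CC(C)C)ccc1O | target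

Total step count: 15. Longest linear sequence: 14 steps (steps 2 to 15, from vanillyl alcohol 3 to 25); step 1 is the side branch.

Steps most likely to fail

Step 10 may lose material to hydride migration from C3 to the carbene carbon, to ylide formation at the ether oxygen, or to addition of the carbene to ring B before insertion takes place. The fallback makes the same C4–C7' bond by polar chemistry. It sets out from lactone 14 and comes back to the route at furofuranone 19.
- The lithium enolate of 14 (LiN(SiMe3)2, 2.2 equiv, THF, −78 °C) is C-acylated with 4-(benzyloxy)-3-methoxybenzoyl chloride to give the α-aroyl lactone F1.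
- DDQ in wet CH2Cl2 then strips the electron-rich benzyl ether from the C9 oxygen. Because C4 of the β-keto lactone epimerises freely, the freed alcohol adds to the ketone from the cis isomer and gives the bicyclic hemiketal F2.
- Ionic reduction (Et3SiH, BF3·OEt2, CH2Cl2, −78 °C), with hydride delivered to the convex face, should then give 19.

In step 13 the cleavage of the C7'–O bond may stall after debenzylation, or hydrogenolysis may run on into the C2–O bond. The fallback replaces surface catalysis by ionic hydrogenation, whose cationic pathway responds far more strongly to the electronic difference between the two rings. It sets out from furofuran 21 and comes back at 23.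
- Excess Et3SiH and BF3·OEt2 in CH2Cl2 at 0 °C should ionise only at C7' and give the O-benzyl ring-opened alcohol F3.
- A short hydrogenolysis (H2, 1 atm, Pd/C, EtOAc) then removes only the phenolic benzyl group and gives 23.

In step 6 the facial selectivity may be poor with the functionalised boronate, or partial E/Z scrambling of the boronate may erode the anti relation. The fallback changes the carbon nucleophile. It sets out from aldehyde 2 and comes back at 10.
- Aldehyde 2 is coupled with the cyclic carbonate of (Z)-but-2-ene-1,4-diol by iridium-catalysed transfer-hydrogenative anti-(hydroxymethyl)allylation. The conditions are [Ir(cod)Cl]2, the SEGPHOS enantiomer that gives the (1S) alcohol, 4-cyano-3-nitrobenzoic acid, catalytic base, i-PrOH as reductant, THF and heat. This gives the anti-1,3-diol F4.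
- The unhindered primary hydroxyl of F4 is then etherified selectively with chloride 5 (Ag2O, catalytic KI, toluene, rt) to give 10.

Further compounds
F1 | step 10 | α-[4-(benzyloxy)-3-methoxybenzoyl] derivative of lactone 14 (C2 S, C3 R, C4 labile) | COc1cc(C(=O)C2C(=O)O[C@H](c3ccc(OS(=O)(=O)c4ccc(C)cc4)c(OC)c3)[C@H]2COCc2ccc(OCc3ccccc3)c(OC)c2)ccc1OCc1ccccc1
F2 | step 10 | bicyclic hemiketal, the C7'-hydroxy derivative of 19 (C2, C3, C4 as in 19; C7' unassigned) | COc1cc(C2(O)[C@H]3C(=O)O[C@H](c4ccc(OS(=O)(=O)c5ccc(C)cc5)c(OC)c4)[C@H]3CO2)ccc1OCc1ccccc1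
F3 | step 13 | (2S,3R,4R)-ring-B O-benzyl ring-A O-tosyl-lariciresinol | COc1cc(C[C@H]2CO[C@H](c3ccc(OS(=O)(=O)c4ccc(C)cc4)c(OC)c3)[C@H]2CO)ccc1OCc1ccccc1
F4 | step 6 | 4-[(1S,2R)-1-hydroxy-2-(hydroxymethyl)but-3-en-1-yl]-2-methoxyphenyl 4-methylbenzenesulfonate | O[C@H](c1ccc(OS(=O)(=O)c2ccc(C)cc2)c(OC)c1)[C@H](C=C)CO
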